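**Plan**
The retrosynthesis first removes the two MOM ethers (O5, O4') and the C3 methoxy group (back to C3–H), then cuts ring C at three bonds: C4a–C4, C4–C3 and O1–C2.
Enabling feature: C4 is a ketone carbon whose only neighbours are C4a of ring A, C3 and its own oxygen, so carbon monoxide can supply it between an iodide on C4a and a terminal alkyne that brings C3, C2 and ring B. O1 is the ring-A phenol oxygen ortho to that iodide.
Forward: ring A iodophenol 8 is made from aldehyde 1 (carbamate, Baeyer–Villiger, MOM ether, carbamate-directed lithiation and iodination, hydrolysis). Ring B alkyne 11 is made from aldehyde 9 (MOM ether, Ohira–Bestmann).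
Ring C is then closed in one palladium-catalysed operation from 8, carbon monoxide and 11. C3 is hydroxylated and methylated, and both MOM groups are removed last.
Stereochemistry: the target has no stereocentre and no stereogenic double bond, so nothing has to be controlled.

Key step: step 8

Remark: both free phenols of the target are carried as methoxymethyl (MOM) ethers so that one mild acid step frees them at the end; 1, 9 and cylinder carbon monoxide are taken as purchased.

**Route**

Step 1
Reactants: 1 (5-hydroxy-3,4-dimethoxybenzaldehyde)
Product: 2 carbamate aldehyde (5-formyl-2,3-dimethoxyphenyl N,N-diethylcarbamate)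
Conditions: Et2NCOCl, K2CO3, MeCN, reflux
Reagents that add atoms: N,N-diethylcarbamoyl chloride, CCN(CC)C(Cl)=O
Why: O-carbamoylation of the phenoxide (nucleophilic acyl substitution) masks the future O1 and installs the group that later directs ortho-lithiation, and the aldehyde is inert to K2CO3.

Step 2
Reactants: 2 (carbamate aldehyde)
Product: 4 phenol carbamate (5-hydroxy-2,3-dimethoxyphenyl N,N-diethylcarbamate), via aryl formate 3 (not isolated)
Conditions: mCPBA, CH2Cl2, 0 °C to rt; then K2CO3 (cat.), MeOH, 0 °C
Reagents that add atoms: 3-chloroperoxybenzoic acid (mCPBA), OOC(=O)c1cccc(Cl)c1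
Why: Baeyer–Villiger (Dakin-type) oxidation, in which the electron-rich aryl group carrying a methoxy group para to the formyl carbon migrates in preference to hydride, and brief methanolysis cleaves the aryl formate while the much less electrophilic dialkylcarbamate stays intact.

Step 3
Reactants: 4 (phenol carbamate)
Product: 5 MOM ether carbamate (2,3-dimethoxy-5-(methoxymethoxy)phenyl N,N-diethylcarbamate)
Conditions: MOMCl, i-Pr2NEt, CH2Cl2, 0 °C to rt
Reagents that add atoms: chloromethyl methyl ether, COCCl
Why: MOM ether formation by O-alkylation of the phenol protects the future 5-OH with a group that tolerates organolithiums, hydroxide, palladium catalysis and amide bases, and that adds a second ortho-directing group.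

Step 4
Reactants: 5 (MOM ether carbamate)
Product: 7 aryl iodide (2-iodo-5,6-dimethoxy-3-(methoxymethoxy)phenyl N,N-diethylcarbamate), via aryllithium 6 (not isolated)
Conditions: s-BuLi, TMEDA, THF, −78 °C; then I2, THF, −78 °C to rt; aq. Na2S2O3 work-up
Reagents that add atoms: iodine, II; sec-butyllithium, [Li]C(C)CC (lithium held only in intermediate 6)
Why: Directed ortho-metalation, in which the only hydrogen ortho to the O-carbamate lies between it and the OMOM group so that both coordinating groups place lithium there at −78 °C (where the carbamoyl group does not migrate), followed by iodine quench of the aryllithium.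

Step 5
Reactants: 7 (aryl iodide)
Product: 8 iodophenol (6-iodo-2,3-dimethoxy-5-(methoxymethoxy)phenol)
Conditions: NaOH, EtOH/H2O, reflux; then aq. NH4Cl
Reagents that add atoms: none
Why: Base hydrolysis of the aryl carbamate (addition–elimination at the carbamate carbonyl with phenoxide as leaving group) frees the phenol, and the MOM ether and the aryl iodide are inert to hydroxide.

Step 6
Reactants: 9 (4-hydroxy-2-methoxybenzaldehyde)
Product: 10 MOM aldehyde (2-methoxy-4-(methoxymethoxy)benzaldehyde)
Conditions: MOMCl, i-Pr2NEt, CH2Cl2, 0 °C to rt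
Reagents that add atoms: chloromethyl methyl ether, COCCl
Why: MOM ether formation by O-alkylation of the acidic para-formyl phenol, with the aldehyde left untouched for the homologation.

Step 7
Reactants: 10 (MOM aldehyde)
Product: 11 arylacetylene (1-ethynyl-2-methoxy-4-(methoxymethoxy)benzene)
Conditions: dimethyl (1-diazo-2-oxopropyl)phosphonate, K2CO3, MeOH, 0 °C to rt
Reagents that add atoms: dimethyl (1-diazo-2-oxopropyl)phosphonate, COP(=O)(OC)C(=[N+]=[N-])C(C)=O
Why: Ohira–Bestmann variant of the Seyferth–Gilbert homologation, in which the diazomethylphosphonate anion released by methanolysis olefinates the aldehyde and loss of nitrogen with a 1,2-hydrogen shift gives the terminal alkyne under conditions that leave the MOM ether alone.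

Step 8
Reactants: 8 (iodophenol); 11 (arylacetylene); 12 (carbon monoxide)
Product: 15 bis-MOM flavone (7,8-dimethoxy-2-[2-methoxy-4-(methoxymethoxy)phenyl]-5-(methoxymethoxy)-4H-chromen-4-one), via ortho-hydroxyaryl ynone 13 (not isolated), via enaminone 14 (not isolated)
Conditions: PdCl2(PPh3)2 (5 mol %), CO (20 atm), Et2NH (solvent and base), 120 °C, autoclave
Reagents that add atoms: carbon monoxide (compound 12), [C-]#[O+]; diethylamine, CCNCC (held only in intermediate 14)
Why: Zerovalent palladium, formed in situ from PdCl2(PPh3)2, inserts into the C–I bond of 8, CO insertion gives an aroylpalladium iodide, and the amine-activated alkyne 11 is transferred to palladium and reductively eliminated to give ortho-hydroxyaryl ynone 13 (a carbonylative Sonogashira-type coupling that forms C4a–C4 and C4–C3). Diethylamine then adds to the ynone to give enaminone 14, and the phenol oxygen attacks the amine-bearing carbon in a 6-endo-trig addition–elimination that forms O1–C2, expels diethylamine and closes ring C as the pyran-4-one. The closest known reaction type is the palladium-catalysed carbonylative annulation of ortho-iodophenols with terminal arylacetylenes in a secondary amine, which gives flavones directly. No stereocentre is formed. The step needs CO insertion to be faster than direct alkynylation and 6-endo closure to be faster than 5-exo closure to an aurone: CO pressure and the electron-rich, doubly ortho-substituted arylpalladium species favour the first, and conversion of the ynone into the enaminone before ring closure secures the second. Regiochemistry is fixed by the substrate, since the iodine sits on the carbon between the free phenol and the MOM ether, so the carbonyl can only enter at C4a and only the free hydroxyl can close the ring.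

Step 9
Reactants: 15 (bis-MOM flavone)
Product: 18 flavonol (3-hydroxy-7,8-dimethoxy-2-[2-methoxy-4-(methoxymethoxy)phenyl]-5-(methoxymethoxy)-4H-chromen-4-one), via 3-lithioflavone 16 (not isolated), via flavone-3-boronate 17 (not isolated)
Conditions: LiN(i-Pr)2, THF, −78 °C; B(OMe)3, −78 °C to rt; AcOH, 30% aq. H2O2, 0 °C to rt
Reagents that add atoms: hydrogen peroxide, OO; lithium diisopropylamide, [Li]N(C(C)C)C(C)C (lithium held only in 16); trimethyl borate, COB(OC)OC (boron held only in 17)
Why: C3 lithiation of the flavone (its only acidic C–H, vinylic and next to the lithium-coordinating C4 carbonyl), borylation and oxidative C–B to C–O conversion is the established deprotonation–borylation–oxidation route from flavones to flavonols, and the MOM and methyl ethers are inert to it.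

Step 10
Reactants: 18 (flavonol)
Product: 19 3-O-methyl flavonol (3,7,8-trimethoxy-2-[2-methoxy-4-(methoxymethoxy)phenyl]-5-(methoxymethoxy)-4H-chromen-4-one)
Conditions: MeI, K2CO3, acetone, reflux
Reagents that add atoms: iodomethane, CI
Why: Williamson O-methylation of the acidic enolic 3-hydroxyl, the only free hydroxyl in the molecule.

Step 11
Reactants: 19 (3-O-methyl flavonol)
Product: 20 target (5,4'-dihydroxy-3,7,8,2'-tetramethoxyflavone)
Conditions: 3 M aq. HCl, MeOH, 50 °C
Reagents that add atoms: none
Why: Acid-catalysed acetal cleavage (transacetalisation to methanol) removes both MOM ethers, while the aryl and enol methyl ethers are stable to dilute acid at this temperature, far below what a Wessely–Moser-type ring opening and reclosure needs.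

**Compound list**
1 | 5-hydroxy-3,4-dimethoxybenzaldehyde | COc1cc(C=O)cc(O)c1OC | starting material
2 | 5-formyl-2,3-dimethoxyphenyl N,N-diethylcarbamate | CCN(CC)C(=O)Oc1cc(C=O)cc(OC)c1OC | intermediate
3 | 5-(formyloxy)-2,3-dimethoxyphenyl N,N-diethylcarbamate (aryl formate, not isolated) | CCN(CC)C(=O)Oc1cc(OC=O)cc(OC)c1OC | intermediate
4 | 5-hydroxy-2,3-dimethoxyphenyl N,N-diethylcarbamate | CCN(CC)C(=O)Oc1cc(O)cc(OC)c1OC | intermediate
5 | 2,3-dimethoxy-5-(methoxymethoxy)phenyl N,N-diethylcarbamate | CCN(CC)C(=O)Oc1cc(OCOC)cc(OC)c1OC | intermediate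
6 | 2-lithio-5,6-dimethoxy-3-(methoxymethoxy)phenyl N,N-diethylcarbamate (aryllithium, not isolated) | CCN(CC)C(=O)Oc1c([Li])c(OCOC)cc(OC)c1OC | intermediate
7 | 2-iodo-5,6-dimethoxy-3-(methoxymethoxy)phenyl N,N-diethylcarbamate | CCN(CC)C(=O)Oc1c(I)c(OCOC)cc(OC)c1OC | intermediate
8 | 6-iodo-2,3-dimethoxy-5-(methoxymethoxy)phenol | Oc1c(I)c(OCOC)cc(OC)c1OC | intermediate
9 | 4-hydroxy-2-methoxybenzaldehyde | COc1cc(O)ccc1C=O | starting material
10 | 2-methoxy-4-(methoxymethoxy)benzaldehyde | COCOc1ccc(C=O)c(OC)c1 | intermediate
11 | 1-ethynyl-2-methoxy-4-(methoxymethoxy)benzene | C#Cc1ccc(OCOC)cc1OC | intermediate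
12 | carbon monoxide | [C-]#[O+] | starting material
13 | 1-[2-hydroxy-3,4-dimethoxy-6-(methoxymethoxy)phenyl]-3-[2-methoxy-4-(methoxymethoxy)phenyl]prop-2-yn-1-one (not isolated) | COCOc1ccc(C#CC(=O)c2c(O)c(OC)c(OC)cc2OCOC)c(OC)c1 | intermediate
14 | 3-(diethylamino)-1-[2-hydroxy-3,4-dimethoxy-6-(methoxymethoxy)phenyl]-3-[2-methoxy-4-(methoxymethoxy)phenyl]prop-2-en-1-one (alkene geometry not fixed, not isolated) | CCN(CC)C(=CC(=O)c1c(O)c(OC)c(OC)cc1OCOC)c1ccc(OCOC)cc1OC | intermediate
15 | 7,8-dimethoxy-2-[2-methoxy-4-(methoxymethoxy)phenyl]-5-(methoxymethoxy)-4H-chromen-4-one | COCOc1ccc(-c2cc(=O)c3c(OCOC)cc(OC)c(OC)c3o2)c(OC)c1 | intermediate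
16 | 3-lithio-7,8-dimethoxy-2-[2-methoxy-4-(methoxymethoxy)phenyl]-5-(methoxymethoxy)-4H-chromen-4-one (not isolated) | [Li]c1c(-c2ccc(OCOC)cc2OC)oc2c(OC)c(OC)cc(OCOC)c2c1=O | intermediate
17 | dimethyl {7,8-dimethoxy-2-[2-methoxy-4-(methoxymethoxy)phenyl]-5-(methoxymethoxy)-4-oxo-4H-chromen-3-yl}boronate (not isolated) | COB(OC)c1c(-c2ccc(OCOC)cc2OC)oc2c(OC)c(OC)cc(OCOC)c2c1=O | intermediate
18 | 3-hydroxy-7,8-dimethoxy-2-[2-methoxy-4-(methoxymethoxy)phenyl]-5-(methoxymethoxy)-4H-chromen-4-one | COCOc1ccc(-c2oc3c(OC)c(OC)cc(OCOC)c3c(=O)c2O)c(OC)c1 | intermediate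
19 | 3,7,8-trimethoxy-2-[2-methoxy-4-(methoxymethoxy)phenyl]-5-(methoxymethoxy)-4H-chromen-4-one | COCOc1ccc(-c2oc3c(OC)c(OC)cc(OCOC)c3c(=O)c2OC)c(OC)c1 | intermediate
20 | 5,4'-dihydroxy-3,7,8,2'-tetramethoxyflavone (5-hydroxy-2-(4-hydroxy-2-methoxyphenyl)-3,7,8-trimethoxy-4H-chromen-4-one) | COc1cc(O)ccc1-c1oc2c(OC)c(OC)cc(O)c2c(=O)c1OC | target

**Totals**
Total step count: 11 steps (ring A: steps 1–5; ring B: steps 6–7; union and finish: steps 8–11).
Longest linear sequence: 9 steps (steps 1–5, then 8–11).

**Steps most likely to fail**

Step 8 (carbonylative annulation). Three processes could drain material. Direct alkynylation may outrun CO insertion, and the coupled alkyne would then cyclise to a 2-arylbenzofuran. Diethylamine may intercept the aroylpalladium species as an amide. Ring closure may drift to the 5-exo mode. The fallback separates the events. Setting out from 8, acetylation (Ac2O, pyridine) should give 6-iodo-2,3-dimethoxy-5-(methoxymethoxy)phenyl acetate F1. Carbonylative Sonogashira coupling of F1 with 11 under CO with PdCl2(PPh3)2 and Et3N in THF, where the tertiary amine can add neither to the aroylpalladium species nor to the product, should give the isolated ynone 2-{3-[2-methoxy-4-(methoxymethoxy)phenyl]prop-2-ynoyl}-5,6-dimethoxy-3-(methoxymethoxy)phenyl acetate F2. Treating F2 with Et2NH in EtOH should cleave the acetate by aminolysis, form the enaminone and close ring C, which rejoins the route at 15.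

Step 9 (C3 hydroxylation). Metalation may be incomplete or misdirected (amide addition at C2, or proton return before the borate is trapped), and the boronate may lose boron to a proton during oxidation. The fallback replaces deprotonation by electrophilic oxidation of the C2–C3 double bond. Setting out from 15, dimethyldioxirane in acetone/CH2Cl2 at 0 °C should give the racemic cis-fused 2,3-epoxy-7,8-dimethoxy-2-[2-methoxy-4-(methoxymethoxy)phenyl]-5-(methoxymethoxy)chroman-4-one F3. Brief exposure of F3 to catalytic TsOH in CH2Cl2 should open the epoxide at C2 and, after proton loss from C3, give the flavonol, which rejoins the route at 18.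

Step 4 (directed lithiation and iodination). Lithiation may compete at the carbon between the OMOM and methoxy groups, and the carbamoyl group may migrate to the lithiated carbon (anionic ortho-Fries shift) if the temperature rises before the quench. The fallback installs iodine by electrophilic substitution before the MOM group is added. Setting out from 4, N-iodosuccinimide in MeCN at 0 °C should iodinate ortho to the free hydroxyl at the carbon para to the 3-methoxy group and give 3-hydroxy-2-iodo-5,6-dimethoxyphenyl N,N-diethylcarbamate F4; any regioisomer would be removed at this stage. MOM protection of F4 (MOMCl, i-Pr2NEt, CH2Cl2) rejoins the route at 7.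

**Further compounds**
F1 | step 8 | 6-iodo-2,3-dimethoxy-5-(methoxymethoxy)phenyl acetate | CC(=O)Oc1c(I)c(OCOC)cc(OC)c1OC
F2 | step 8 | 2-{3-[2-methoxy-4-(methoxymethoxy)phenyl]prop-2-ynoyl}-5,6-dimethoxy-3-(methoxymethoxy)phenyl acetate | CC(=O)Oc1c(C(=O)C#Cc2ccc(OCOC)cc2OC)c(OCOC)cc(OC)c1OC
F3 | step 9 | 2,3-epoxy-7,8-dimethoxy-2-[2-methoxy-4-(methoxymethoxy)phenyl]-5-(methoxymethoxy)chroman-4-one (racemic, cis-fused; one enantiomer drawn) | COCOc1ccc([C@]23O[C@H]2C(=O)c4c(OCOC)cc(OC)c(OC)c4O3)c(OC)c1
F4 | step 4 | 3-hydroxy-2-iodo-5,6-dimethoxyphenyl N,N-diethylcarbamate | CCN(CC)C(=O)Oc1c(I)c(O)cc(OC)c1OC
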